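**Retrosynthetic overview**
1. Target 20 comes from O-methylation of the enolic OH of isotetronic acid 19 (last step).
2. 19 comes from an aldol–lactonization of two arylpyruvate units, as in the fungal pathway: persilylated 3,4-dihydroxyphenylpyruvic acid 16 (donor) adds to chromanyl pyruvate 11 (acceptor), forming furanone C-3–C-2 and then O-1–C-5. A chiral copper Lewis acid sets the quaternary centre.
3. 11 comes from chroman aldehyde 7 (Horner–Wadsworth–Emmons, enamide hydrolysis); 16 comes from 3,4-dihydroxybenzaldehyde (azlactone, hydrolysis, silylation).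
4. 7 comes from 6-endo phenol-onto-epoxide closure of an (S)-prenyl epoxide (Shi epoxidation), itself from C-prenylation of 4-hydroxybenzaldehyde.
5. Ring order: dihydropyran ring of the chroman first (step 4), butenolide ring last (step 10).

Stereochemical reading used: the SMILES corresponds to 2S at the furanone quaternary carbon and 3S at the chromanol carbon.

**Step 1**
Reactants: 1 4-hydroxybenzaldehyde; 2 1-bromo-3-methylbut-2-ene (prenyl bromide)
Product: 3 4-hydroxy-3-(3-methylbut-2-en-1-yl)benzaldehyde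
Conditions: KOH, H2O, rt, 24 h
Reagents that add atoms: none
Why: Ortho C-alkylation of a phenoxide (C-prenylation) in water, where the solvated oxygen is shielded and the blocked para position leaves only the ortho carbon; the yield is modest (about 35–40%) and the O-prenyl ether is removed by chromatography.

**Step 2**
Reactants: 3 4-hydroxy-3-(3-methylbut-2-en-1-yl)benzaldehyde
Product: 4 3-(3-methylbut-2-en-1-yl)-4-[(triisopropylsilyl)oxy]benzaldehyde
Conditions: TIPSCl, imidazole, DMF, rt
Reagents that add atoms: triisopropylsilyl chloride, CC(C)[Si](Cl)(C(C)C)C(C)C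
Why: Standard phenol silylation; the bulky TIPS ether is chosen to survive the pH 10.5 epoxidation medium so that no phenoxide can open the epoxide in the 5-exo sense.

**Step 3**
Reactants: 4 3-(3-methylbut-2-en-1-yl)-4-[(triisopropylsilyl)oxy]benzaldehyde
Product: 5 3-{[(2S)-3,3-dimethyloxiran-2-yl]methyl}-4-[(triisopropylsilyl)oxy]benzaldehyde
Conditions: ent-Shi ketone (L-fructose-derived, 30 mol%), Oxone (2KHSO5·KHSO4·K2SO4), K2CO3, Bu4NHSO4, MeCN–DMM–aq. Na2B4O7 buffer (pH 10.5), 0 °C
Reagents that add atoms: potassium peroxymonosulfate (active part of Oxone), [K+].[O-]S(=O)(=O)OO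
Why: Shi asymmetric epoxidation of the electron-rich trisubstituted alkene through the spiro dioxirane transition state; the D-fructose ketone gives the R epoxide for R-CH2-CH=CMe2 olefins, so the enantiomeric ketone delivers the 2S epoxide.

**Step 4**
Reactants: 5 3-{[(2S)-3,3-dimethyloxiran-2-yl]methyl}-4-[(triisopropylsilyl)oxy]benzaldehyde
Product: 7 (3S)-3-hydroxy-2,2-dimethyl-3,4-dihydro-2H-chromene-6-carbaldehyde, via epoxy phenol 6 (not isolated)
Conditions: TBAF, AcOH (3 equiv), THF, −20 °C, cold pH 5 wash; then CSA (20 mol%), CH2Cl2, 0 °C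
Reagents that add atoms: none
Why: Buffered fluoride desilylation keeps the phenol neutral, and Brønsted acid then drives the 6-endo (Markovnikov) phenol-onto-epoxide opening at the tertiary carbon, the chroman-forming event of the biosynthesis; the secondary C–O bond is not broken, so 2S in the epoxide becomes 3S in the chromanol.

**Step 5**
Reactants: 7 (3S)-3-hydroxy-2,2-dimethyl-3,4-dihydro-2H-chromene-6-carbaldehyde; 8 methyl 2-[(tert-butoxycarbonyl)amino]-2-(dimethoxyphosphoryl)acetate (racemic)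
Product: 9 methyl (2Z)-2-[(tert-butoxycarbonyl)amino]-3-[(3S)-3-hydroxy-2,2-dimethyl-3,4-dihydro-2H-chromen-6-yl]prop-2-enoate
Conditions: DBU, CH2Cl2, 0 °C → rt
Reagents that add atoms: none
Why: Horner–Wadsworth–Emmons olefination with the Schmidt phosphonoglycinate is Z-selective and tolerates the free secondary alcohol.

**Step 6**
Reactants: 9 methyl (2Z)-2-[(tert-butoxycarbonyl)amino]-3-[(3S)-3-hydroxy-2,2-dimethyl-3,4-dihydro-2H-chromen-6-yl]prop-2-enoate
Product: 11 methyl 3-[(3S)-3-hydroxy-2,2-dimethyl-3,4-dihydro-2H-chromen-6-yl]-2-oxopropanoate, via free enamino ester 10 (not isolated)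
Conditions: TFA, CH2Cl2, 0 °C; then H2O–THF, rt
Reagents that add atoms: water, O
Why: Acidolysis of the Boc group gives a primary enamine that tautomerizes to the iminium and is hydrolysed to the α-keto ester (enamine hydrolysis); the acidic aqueous work-up leaves the keto tautomer enriched, and it is used without chromatography.

**Step 7**
Reactants: 12 3,4-dihydroxybenzaldehyde; 13 N-acetylglycine
Product: 14 (4Z)-4-[(3,4-diacetoxyphenyl)methylidene]-2-methyl-1,3-oxazol-5(4H)-one
Conditions: Ac2O, NaOAc, 110 °C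
Reagents that add atoms: acetic anhydride, CC(=O)OC(C)=O
Why: Erlenmeyer–Plöchl azlactone synthesis with in situ acetylation of the catechol, giving the thermodynamic Z isomer.

**Step 8**
Reactants: 14 (4Z)-4-[(3,4-diacetoxyphenyl)methylidene]-2-methyl-1,3-oxazol-5(4H)-one
Product: 15 (2Z)-3-(3,4-dihydroxyphenyl)-2-hydroxyprop-2-enoic acid (enol form of 3,4-dihydroxyphenylpyruvic acid)
Conditions: 3 M HCl (aq), reflux, N2
Reagents that add atoms: water, O
Why: Acid hydrolysis of the azlactone, the enamide and both aryl acetates gives the arylpyruvic acid, which crystallizes as its Z enol (classical arylpyruvic acid preparation).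

**Step 9**
Reactants: 15 (2Z)-3-(3,4-dihydroxyphenyl)-2-hydroxyprop-2-enoic acid
Product: 16 trimethylsilyl (2Z)-3-[3,4-bis(trimethylsilyloxy)phenyl]-2-(trimethylsilyloxy)prop-2-enoate
Conditions: HMDS (3 equiv), MeCN, 70 °C; volatiles removed in vacuo, used crude under argon
Reagents that add atoms: hexamethyldisilazane, C[Si](C)(C)N[Si](C)(C)C
Why: Exhaustive O-silylation of the acid, the enol and both phenols (ammonia is the only by-product) turns the enol into a geometry-defined enolsilane and masks the catechol without a separate protection step.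

**Step 10**
Reactants: 11 methyl 3-[(3S)-3-hydroxy-2,2-dimethyl-3,4-dihydro-2H-chromen-6-yl]-2-oxopropanoate (1.0 equiv); 16 trimethylsilyl (2Z)-3-[3,4-bis(trimethylsilyloxy)phenyl]-2-(trimethylsilyloxy)prop-2-enoate (1.6 equiv)
Product: 19 methyl (2S)-3-(3,4-dihydroxyphenyl)-4-hydroxy-2-{[(3S)-3-hydroxy-2,2-dimethyl-3,4-dihydro-2H-chromen-6-yl]methyl}-5-oxo-2,5-dihydrofuran-2-carboxylate, via silylated aldol adduct 17 (not isolated), via seco hydroxy keto acid 18 (not isolated)
Conditions: Cu(OTf)2 (10 mol%), (S,S)-tBu-box (11 mol%), THF, −78 → −30 °C; then 1 M HCl, THF, rt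
Reagents that add atoms: none
Why: Proposed new method: 16 is a role-locked enolsilane of the catechol pyruvate (it has no ketone and cannot act as acceptor), while the 1,2-dicarbonyl of 11 chelates divalent copper in a square-planar complex whose tert-butyl group shields the re face, so attack on the si face of the ketone sets 2S by the same model that gives S products from pyruvate esters; aqueous acid then removes all silyl groups and the tertiary alcohol closes onto the α-keto acid to give the enol-stabilized butenolide, the aldol–lactonization by which the producing fungus joins two arylpyruvates; the closest known reactions are the Cu(OTf)2–bis(oxazoline)-catalysed Mukaiyama aldol of enolsilanes with pyruvate esters, Lewis acid aldols of silyl 2-silyloxyacrylates, and the base-mediated aldol–lactone dimerization of arylpyruvates.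

**Step 11**
Reactants: 19 methyl (2S)-3-(3,4-dihydroxyphenyl)-4-hydroxy-2-{[(3S)-3-hydroxy-2,2-dimethyl-3,4-dihydro-2H-chromen-6-yl]methyl}-5-oxo-2,5-dihydrofuran-2-carboxylate
Product: 20 methyl (2S)-3-(3,4-dihydroxyphenyl)-2-{[(3S)-3-hydroxy-2,2-dimethyl-3,4-dihydro-2H-chromen-6-yl]methyl}-4-methoxy-5-oxo-2,5-dihydrofuran-2-carboxylate (target)
Conditions: TMSCHN2 (1.05 equiv), PhMe–MeOH (4:1), 0 °C
Reagents that add atoms: trimethylsilyldiazomethane, C[Si](C)(C)C=[N+]=[N-]
Why: Diazoalkane O-methylation is governed by acidity, and the enol flanked by the lactone carbonyl is the most acidic OH (above the catechol and far above the secondary alcohol), so one equivalent methylates it selectively without touching either stereocenter.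

**Compound list**
1 | 4-hydroxybenzaldehyde | O=Cc1ccc(O)cc1 | starting material
2 | 1-bromo-3-methylbut-2-ene (prenyl bromide) | CC(C)=CCBr | starting material
3 | 4-hydroxy-3-(3-methylbut-2-en-1-yl)benzaldehyde | CC(C)=CCc1cc(C=O)ccc1O | intermediate
4 | 3-(3-methylbut-2-en-1-yl)-4-[(triisopropylsilyl)oxy]benzaldehyde | CC(C)=CCc1cc(C=O)ccc1O[Si](C(C)C)(C(C)C)C(C)C | intermediate
5 | 3-{[(2S)-3,3-dimethyloxiran-2-yl]methyl}-4-[(triisopropylsilyl)oxy]benzaldehyde | CC(C)[Si](C(C)C)(C(C)C)Oc1ccc(C=O)cc1C[C@@H]1OC1(C)C | intermediate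
6 | 3-{[(2S)-3,3-dimethyloxiran-2-yl]methyl}-4-hydroxybenzaldehyde (not isolated) | O=Cc1ccc(O)c(C[C@@H]2OC2(C)C)c1 | intermediate
7 | (3S)-3-hydroxy-2,2-dimethyl-3,4-dihydro-2H-chromene-6-carbaldehyde | O=Cc1ccc2OC(C)(C)[C@@H](O)Cc2c1 | intermediate
8 | methyl 2-[(tert-butoxycarbonyl)amino]-2-(dimethoxyphosphoryl)acetate (racemic) | COC(=O)C(NC(=O)OC(C)(C)C)P(=O)(OC)OC | starting material
9 | methyl (2Z)-2-[(tert-butoxycarbonyl)amino]-3-[(3S)-3-hydroxy-2,2-dimethyl-3,4-dihydro-2H-chromen-6-yl]prop-2-enoate | COC(=O)/C(NC(=O)OC(C)(C)C)=C/c1ccc2OC(C)(C)[C@@H](O)Cc2c1 | intermediate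
10 | methyl (2Z)-2-amino-3-[(3S)-3-hydroxy-2,2-dimethyl-3,4-dihydro-2H-chromen-6-yl]prop-2-enoate (not isolated; present as its trifluoroacetate salt) | COC(=O)/C(N)=C/c1ccc2OC(C)(C)[C@@H](O)Cc2c1 | intermediate
11 | methyl 3-[(3S)-3-hydroxy-2,2-dimethyl-3,4-dihydro-2H-chromen-6-yl]-2-oxopropanoate | COC(=O)C(=O)Cc1ccc2OC(C)(C)[C@@H](O)Cc2c1 | intermediate
12 | 3,4-dihydroxybenzaldehyde | O=Cc1ccc(O)c(O)c1 | starting material
13 | N-acetylglycine | CC(=O)NCC(=O)O | starting material
14 | (4Z)-4-[(3,4-diacetoxyphenyl)methylidene]-2-methyl-1,3-oxazol-5(4H)-one | CC1=N/C(=C\c2ccc(OC(C)=O)c(OC(C)=O)c2)C(=O)O1 | intermediate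
15 | (2Z)-3-(3,4-dihydroxyphenyl)-2-hydroxyprop-2-enoic acid | OC(=O)/C(O)=C/c1ccc(O)c(O)c1 | intermediate
16 | trimethylsilyl (2Z)-3-[3,4-bis(trimethylsilyloxy)phenyl]-2-(trimethylsilyloxy)prop-2-enoate | C[Si](C)(C)OC(=O)/C(O[Si](C)(C)C)=C/c1ccc(O[Si](C)(C)C)c(O[Si](C)(C)C)c1 | intermediate
17 | trimethylsilyl (4S)-3-[3,4-bis(trimethylsilyloxy)phenyl]-5-[(3S)-3-hydroxy-2,2-dimethyl-3,4-dihydro-2H-chromen-6-yl]-4-(methoxycarbonyl)-2-oxo-4-(trimethylsilyloxy)pentanoate (C-3 epimer mixture, not isolated) | COC(=O)[C@@](Cc1ccc2OC(C)(C)[C@@H](O)Cc2c1)(O[Si](C)(C)C)C(C(=O)C(=O)O[Si](C)(C)C)c1ccc(O[Si](C)(C)C)c(O[Si](C)(C)C)c1 | intermediate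
18 | (4S)-3-(3,4-dihydroxyphenyl)-4-hydroxy-5-[(3S)-3-hydroxy-2,2-dimethyl-3,4-dihydro-2H-chromen-6-yl]-4-(methoxycarbonyl)-2-oxopentanoic acid (C-3 epimer mixture, not isolated) | COC(=O)[C@](O)(Cc1ccc2OC(C)(C)[C@@H](O)Cc2c1)C(C(=O)C(=O)O)c1ccc(O)c(O)c1 | intermediate
19 | methyl (2S)-3-(3,4-dihydroxyphenyl)-4-hydroxy-2-{[(3S)-3-hydroxy-2,2-dimethyl-3,4-dihydro-2H-chromen-6-yl]methyl}-5-oxo-2,5-dihydrofuran-2-carboxylate | COC(=O)[C@@]1(Cc2ccc3c(c2)C[C@H](O)C(C)(C)O3)OC(=O)C(O)=C1c1ccc(O)c(O)c1 | intermediate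
20 | methyl (2S)-3-(3,4-dihydroxyphenyl)-2-{[(3S)-3-hydroxy-2,2-dimethyl-3,4-dihydro-2H-chromen-6-yl]methyl}-4-methoxy-5-oxo-2,5-dihydrofuran-2-carboxylate | COC(=O)[C@@]1(Cc2ccc3c(c2)C[C@H](O)C(C)(C)O3)OC(=O)C(OC)=C1c1ccc(O)c(O)c1 | target

**Step count**
Total: 11 steps (acceptor arm steps 1–6, donor arm steps 7–9, union and finish steps 10–11).
Longest linear sequence: 8 steps (1–6, 10, 11).

**Three steps most likely to fail, with fallbacks**

Step 10 (cross aldol–lactonization). The arylpyruvate 11 is largely enolized in organic solvents. The enol is a poor electrophile and could exchange silyl groups with 16, which would scramble donor and acceptor roles. The sense and level of induction rest on analogy with simple pyruvates. The fallback sets out from 15 and 11. Acid 15 is esterified (MeOH, TMSCl, rt) to methyl (2Z)-3-(3,4-dihydroxyphenyl)-2-hydroxyprop-2-enoate F1. F1 (3 equiv, so that it is the statistical donor) is condensed with 11 under DBU in DMF at 0 °C under argon, the thermodynamic aldol–lactonization used to dimerize arylpyruvates. This is not stereoselective at C-2 and gives 19 together with its epimer methyl (2R)-3-(3,4-dihydroxyphenyl)-4-hydroxy-2-{[(3S)-3-hydroxy-2,2-dimethyl-3,4-dihydro-2H-chromen-6-yl]methyl}-5-oxo-2,5-dihydrofuran-2-carboxylate F2. The two are diastereomers because of the fixed chromanol centre and are separated by preparative HPLC. The route is rejoined at 19.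

Step 4 (6-endo closure). Under weakly acidic or basic conditions the phenol opens the epoxide at the secondary carbon (5-exo) to give the hydroxyisopropyl dihydrobenzofuran instead. The fallback sets out from 3 and replaces steps 2–4 with a chromene oxidation. DDQ in refluxing benzene cyclizes 3 to 2,2-dimethyl-2H-chromene-6-carbaldehyde F3. Jacobsen epoxidation with (S,S)-(salen)MnCl, NaOCl and 4-phenylpyridine N-oxide in CH2Cl2 at 0 °C gives (3S,4S)-3,4-epoxy-2,2-dimethylchroman-6-carbaldehyde F4. Hydrogenolysis of the benzylic C–O bond (H2, Pd(OH)2/C, EtOAc, stopped after one equivalent to spare the aldehyde) leaves the 3S alcohol. The route is rejoined at 7.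

Step 11 (selective enol methylation). The acidity margin between the enol and the catechol is only about two pKa units, so some phenol methylation is possible. The fallback sets out from 19 and masks the catechol. Phenylboronic acid (1.05 equiv, MgSO4, THF) converts 19 into methyl (2S)-4-hydroxy-2-{[(3S)-3-hydroxy-2,2-dimethyl-3,4-dihydro-2H-chromen-6-yl]methyl}-5-oxo-3-(2-phenyl-1,3,2-benzodioxaborol-5-yl)-2,5-dihydrofuran-2-carboxylate F5. The enol is then the only acidic OH, and excess TMSCHN2 in PhMe–MeOH gives the 4-methoxy boronate methyl (2S)-2-{[(3S)-3-hydroxy-2,2-dimethyl-3,4-dihydro-2H-chromen-6-yl]methyl}-4-methoxy-5-oxo-3-(2-phenyl-1,3,2-benzodioxaborol-5-yl)-2,5-dihydrofuran-2-carboxylate F6. The boronate is hydrolysed by stirring in wet THF and the boronic acid is removed on silica. The route is rejoined at 20.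

**Further compounds**
F1 | step 10 | methyl (2Z)-3-(3,4-dihydroxyphenyl)-2-hydroxyprop-2-enoate | COC(=O)/C(O)=C/c1ccc(O)c(O)c1
F2 | step 10 | methyl (2R)-3-(3,4-dihydroxyphenyl)-4-hydroxy-2-{[(3S)-3-hydroxy-2,2-dimethyl-3,4-dihydro-2H-chromen-6-yl]methyl}-5-oxo-2,5-dihydrofuran-2-carboxylate | COC(=O)[C@]1(Cc2ccc3c(c2)C[C@H](O)C(C)(C)O3)OC(=O)C(O)=C1c1ccc(O)c(O)c1
F3 | step 4 | 2,2-dimethyl-2H-chromene-6-carbaldehyde | CC1(C)C=Cc2cc(C=O)ccc2O1
F4 | step 4 | (3S,4S)-3,4-epoxy-2,2-dimethylchroman-6-carbaldehyde | O=Cc1ccc2OC(C)(C)[C@H]3O[C@H]3c2c1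
F5 | step 11 | methyl (2S)-4-hydroxy-2-{[(3S)-3-hydroxy-2,2-dimethyl-3,4-dihydro-2H-chromen-6-yl]methyl}-5-oxo-3-(2-phenyl-1,3,2-benzodioxaborol-5-yl)-2,5-dihydrofuran-2-carboxylate | COC(=O)[C@@]1(Cc2ccc3c(c2)C[C@H](O)C(C)(C)O3)OC(=O)C(O)=C1c1ccc2OB(c3ccccc3)Oc2c1
F6 | step 11 | methyl (2S)-2-{[(3S)-3-hydroxy-2,2-dimethyl-3,4-dihydro-2H-chromen-6-yl]methyl}-4-methoxy-5-oxo-3-(2-phenyl-1,3,2-benzodioxaborol-5-yl)-2,5-dihydrofuran-2-carboxylate | COC(=O)[C@@]1(Cc2ccc3c(c2)C[C@H](O)C(C)(C)O3)OC(=O)C(OC)=C1c1ccc2OB(c3ccccc3)Oc2c1
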